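**Assumption:** the acyl chain of the SMILES is read as thirty carbons (triacontanoyl, C1 carbonyl to C30 methyl). The molecule has no stereocentre and is achiral, so no step has to set or preserve configuration.

**Route in one sentence:** a mixed Kolbe anodic decarboxylative cross-coupling of palmitic acid with the hexadecanedioic acid half-ester of O-acetyltyrosol forges the C15–C16 bond of the C30 chain with the phenethyl ester already in place.

## Structural features

The target is an achiral ester. An unbranched, saturated C30 acyl chain (C1 carbonyl to C30 methyl) is joined through the ester oxygen to the C8'H2–C7'H2 tether of a 1,4-disubstituted benzene ring (C1'–C6') that carries a free hydroxyl on C4'. The benzene ring is the only ring, and there is no stereocentre and no double bond outside it. The fragile groups are the C1 ester (bases, nucleophiles, transesterification) and the free phenol, which is easily oxidised and competes with the primary hydroxyl for acylating agents. The real difficulty lies in the chain: twenty-eight consecutive methylene groups without a functional handle, in a C30 acid that is a scarce, waxy and poorly soluble material, whereas C16 acids are commodities. A smaller issue is telling apart the two hydroxyls of the aromatic alcohol portion. The key step exploits the unfunctionalised C15–C16 bond at the exact midpoint of the chain: homolytic cleavage leaves two C15 primary alkyl radicals, each a C16 carboxylic acid less CO2, so the bond can be made by anodic decarboxylative radical cross-coupling of two C16 acids.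

## Logic of the disconnections

**10 to 9.** In the reverse sense an acyl cap is added: the bond in question is the O–C(acyl) bond between the oxygen on C4' and a two-carbon acyl group. The reason is that a free phenol would be oxidised at an anode before any carboxylate, whereas the aryl ester lowers the electron density of the ring. There is no gain in size, but the cap makes the key step permissible. The demand on the forward step is cleavage of the aryl ester without touching the C1 alkyl ester; the better leaving-group ability of an aryloxide makes this feasible.

**9 to 5 and 6, through 7 and 8.** The C15–C16 bond is cut homolytically to the radicals 8 (C1–C15 with the complete ester and arene) and 7 (C16–C30). Each radical is traced to a carboxylic acid with one more carbon, 5 and 6, the extra carbons leaving as CO2. The cut is placed there because it is the one interior bond whose two halves both map onto C16 acids. The gain is that the C30 chain, the only costly element of the target, is replaced by two C16 chains of commodity length, and the skeleton is complete after the coupling. The demands are that both radicals are formed side by side and combine faster than they are oxidised further, that cross-coupling is favoured over homo-coupling (by excess of the cheap partner 6), and that the anode discharges carboxylate and not the arene.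

**5 to 4.** The O–C(CH3)3 bond at the distal carboxyl (C16 of the diacid unit) is restored. The two ends of the diacid have to be told apart, and a tert-butyl ester does this with a cleavage mode (alkyl–oxygen, acid) that the other two esters cannot follow. The forward step must free the acid without touching the aryl ester or the phenethyl ester.

**4 to 3, and 3 to 1 and 2.** First the acyl cap on O4' is removed to give 3. Then the C8'–O bond of the phenethyl ester is cut, so that the ester oxygen stays with the acid 2 and C8' becomes the electrophilic carbon of 1. Forming the ester by alkylating a carboxylate with activated C8' lets the two hydroxyls of 1 be told apart by acidity, so the phenol needs no prior protection. The gain is two purchasable materials. The demand is that the carboxylate of 2 outcompetes the phenol of 1 as the nucleophile.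

## Other disconnections considered

**Alternative 1:** Cut the acyl C1–O bond. The forward key step is a chemoselective esterification of 1 with triacontanoic acid A1 (Mitsunobu or lipase conditions) to give 10 directly. This is the first route that comes to mind and is the shortest, at one step. It is not chosen because it buys the whole difficulty of the target as the scarce, poorly soluble C30 acid A1 and contributes nothing to chain construction. The chosen plan builds the chain from two C16 commodity acids and reaches any homologue by changing the fatty acid.

**Alternative 2:** Cut C9–C10 as an alkene. Dec-9-enoic acid A2 would be esterified with 1 to 2-(4-hydroxyphenyl)ethyl dec-9-enoate A3. The key step is a ruthenium-catalysed cross-metathesis of A3 with docos-1-ene A4 to 2-(4-hydroxyphenyl)ethyl triacont-9-enoate A5, followed by hydrogenation to 10. Cross-metathesis of two unhindered terminal alkenes is as statistical as the radical coupling. In addition, ruthenium hydride species can move the double bonds before metathesis, which would give C29 and C31 homologues that are practically inseparable from 10 after hydrogenation. A redox adjustment step is also needed. The chosen coupling fixes the chain length by the carbon count of the two acids and delivers the saturated bond directly.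

**Alternative 3:** Cut the O–C8' bond and form it by addition to a C7'=C8' alkene. The key step is an anti-Markovnikov hydroacyloxylation of 4-vinylphenyl acetate A6 with A1 under acridinium photoredox and hydrogen-atom-transfer co-catalysis, giving 9, then step 4. The mechanism requires one-electron oxidation of the styrene to its radical cation. With an acetoxy instead of an alkoxy substituent the styrene sits at the edge of the oxidising power of the excited catalyst and is prone to radical-cation oligomerisation. The waxy acid A1 would have to be the limiting reagent in a polar medium, and the C30 chain is still purchased. The chain problem stays untouched.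

Key step: step 3

## Steps

Step 1
Reactants: 1 tyrosol [2-(4-hydroxyphenyl)ethanol]; 2 16-(tert-butoxy)-16-oxohexadecanoic acid
Product: 4 2-(4-acetoxyphenyl)ethyl tert-butyl hexadecanedioate, via tert-butyl 2-(4-hydroxyphenyl)ethyl hexadecanedioate 3 (not isolated)
Conditions: PPh3, DIAD, THF, 0 °C to rt; then Ac2O, Et3N, DMAP (cat.), rt
Reagents that add atoms: acetic anhydride, CC(=O)OC(C)=O
Why: Mitsunobu esterification: the PPh3/DIAD adduct is protonated by the most acidic partner, the carboxylic acid (pKa about 5 against about 10 for the phenol), and the carboxylate displaces the activated primary C8' oxygen, so the aliphatic hydroxyl is esterified and the phenol is left free. The free phenol of 3 is then acetylated in the same flask by DMAP-catalysed acyl transfer; the tert-butyl ester is inert to both stages.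

Step 2
Reactants: 4 2-(4-acetoxyphenyl)ethyl tert-butyl hexadecanedioate
Product: 5 16-[2-(4-acetoxyphenyl)ethoxy]-16-oxohexadecanoic acid
Conditions: TFA/CH2Cl2 (1:3), 0 °C to rt
Reagents that add atoms: none
Why: Acidolysis of the tert-butyl ester by alkyl–oxygen cleavage (tert-butyl cation lost as isobutene). The primary phenethyl ester and the aryl acetate cannot ionise in this way and are stable to anhydrous TFA at room temperature.

Step 3
Reactants: 5 16-[2-(4-acetoxyphenyl)ethoxy]-16-oxohexadecanoic acid; 6 palmitic acid (hexadecanoic acid)
Product: 9 2-(4-acetoxyphenyl)ethyl triacontanoate, via pentadecyl radical 7 (not isolated), via 15-[2-(4-acetoxyphenyl)ethoxy]-15-oxopentadecyl radical 8 (not isolated)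
Conditions: 6 (5 equiv), KOH (10 mol% of total acid), acetone, RVC/RVC, undivided cell, rapid alternating polarity (50 ms), constant current, 30–35 °C
Reagents that add atoms: none
Why: Mixed Kolbe electrolysis: the carboxylates of 5 and 6 are each oxidised by one electron at the anode, the acyloxy radicals lose CO2 within nanoseconds, and the primary radicals 8 and 7 combine at near diffusion-controlled rate in the thin reaction layer at the electrode to form the C15–C16 bond, while the acid protons are reduced to H2 at the counter electrode and regenerate carboxylate, so the base is catalytic. The closest known reaction type is the anodic cross-coupling of a fatty acid with a dicarboxylic acid half-ester, the classical electrochemical route to long unbranched chains, here run with alternating polarity on carbon in a non-nucleophilic solvent. No ring is closed and no stereocentre is formed. The step needs cross-coupling over homo-coupling, which is statistical for two primary radicals of equal reactivity and is secured by the fivefold excess of cheap 6, so that almost every 8 meets a 7; the two homo-dimers differ from 9 by one polar end group in either direction and should separate cleanly on silica. It needs radical coupling and not further oxidation to a cation, which is secured by both radicals being unstabilised primary alkyls whose nearest heteroatom is fourteen atoms away. It needs the anode to discharge carboxylate and not the arene, which is secured by the acetyl group on O4' (an aryl acetate is oxidised well above an alkyl carboxylate, whereas a free phenol or phenolate would be oxidised first) and by the excess of 6, which keeps the medium acidic to the end so that neither ester is solvolysed.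

Step 4
Reactants: 9 2-(4-acetoxyphenyl)ethyl triacontanoate
Product: 10 basalethanolide B [2-(4-hydroxyphenyl)ethyl triacontanoate]
Conditions: pyrrolidine (3 equiv), THF, 0 °C to rt
Reagents that add atoms: none
Why: Chemoselective aminolysis of the aryl acetate: aryloxide (pKa about 10) is a far better leaving group than the alkoxide of the phenethyl ester (pKa about 16), so the secondary amine is acetylated by the aryl ester orders of magnitude faster than it attacks the hindered, lipophilic C1 alkyl ester. THF keeps the waxy substrate in solution.

## Compound list

1 | tyrosol, 2-(4-hydroxyphenyl)ethanol | OCCc1ccc(O)cc1 | starting material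
2 | 16-(tert-butoxy)-16-oxohexadecanoic acid | OC(=O)CCCCCCCCCCCCCCC(=O)OC(C)(C)C | starting material
3 | tert-butyl 2-(4-hydroxyphenyl)ethyl hexadecanedioate | CC(C)(C)OC(=O)CCCCCCCCCCCCCCC(=O)OCCc1ccc(O)cc1 | intermediate (not isolated)
4 | 2-(4-acetoxyphenyl)ethyl tert-butyl hexadecanedioate | CC(C)(C)OC(=O)CCCCCCCCCCCCCCC(=O)OCCc1ccc(OC(C)=O)cc1 | intermediate
5 | 16-[2-(4-acetoxyphenyl)ethoxy]-16-oxohexadecanoic acid | OC(=O)CCCCCCCCCCCCCCC(=O)OCCc1ccc(OC(C)=O)cc1 | intermediate
6 | palmitic acid (hexadecanoic acid) | CCCCCCCCCCCCCCCC(=O)O | starting material
7 | pentadecyl radical | [CH2]CCCCCCCCCCCCCC | intermediate (not isolated)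
8 | 15-[2-(4-acetoxyphenyl)ethoxy]-15-oxopentadecyl radical | [CH2]CCCCCCCCCCCCCC(=O)OCCc1ccc(OC(C)=O)cc1 | intermediate (not isolated)
9 | 2-(4-acetoxyphenyl)ethyl triacontanoate | CCCCCCCCCCCCCCCCCCCCCCCCCCCCCC(=O)OCCc1ccc(OC(C)=O)cc1 | intermediate
10 | basalethanolide B, 2-(4-hydroxyphenyl)ethyl triacontanoate | CCCCCCCCCCCCCCCCCCCCCCCCCCCCCC(=O)OCCc1ccc(O)cc1 | target

## Step count and least certain steps

Total step count: 4. Longest linear sequence: 4 steps (1 and 2 to 4, then 5, 9 and 10; 6 is purchased and enters in step 3).

**Step 3 (key step).** The most likely failures are processes at the electrode. Competitive oxidation of the acetoxyarene could occur once the carboxylate layer is depleted. The waxy C30 and C40 products could precipitate and passivate the carbon surface. Statistical homo-coupling and disproportionation of the radicals would cut the share of cross-product. The fallback sets out from 5 and returns to the route at 9, replacing the anodic radical–radical union by a nickel-catalysed decarboxylative alkyl–alkyl Negishi coupling. Acid 5 would be condensed with N-hydroxyphthalimide (N,N'-diisopropylcarbodiimide, DMAP cat., CH2Cl2) to the redox-active ester 1,3-dioxoisoindolin-2-yl 2-(4-acetoxyphenyl)ethyl hexadecanedioate F1. Purchased 1-bromopentadecane (CCCCCCCCCCCCCCCBr) would be turned with Mg in THF into pentadecylmagnesium bromide F2 and transmetalated with ZnCl2 (0.5 equiv) to dipentadecylzinc F3. F1 and F3 would then be coupled (NiCl2·glyme, a 2,2'-bipyridine ligand, THF/DMF, rt) to give 9; organozinc reagents of this kind should leave both esters untouched.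

**Step 1.** The most likely failure is loss of chemoselectivity in the Mitsunobu stage: alkylation of the phenol oxygen of a second molecule of 1 by the activated C8' (oligomeric aryl ethers), or elimination to the styrene. Acetic anhydride may also be consumed by the reduced azo reagent in the one-pot acetylation. The fallback sets out from 1 and returns at 4, reversing the order so that no free phenol is ever exposed to an alkylating species. Compound 1 would be acetylated at the phenol only (Ac2O, 1 equiv aqueous NaOH, 0 °C, where the phenolate reacts and the alcohol does not) to 4-(2-hydroxyethyl)phenyl acetate F4. F4 would then be acylated with 2 under Steglich conditions (EDC·HCl, DMAP cat., CH2Cl2) to give 4.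

**Step 4.** The most likely failures are slow or incomplete aminolysis because the waxy substrate aggregates or crystallises at low temperature, and, if the reaction is forced, partial cleavage of the phenethyl ester. The fallback sets out from 3 (isolated after the Mitsunobu stage of step 1) and returns at 10, replacing the nucleophilic deprotection by a hydrogenolytic one. Compound 3 would be converted with benzyl chloroformate and pyridine (CH2Cl2, 0 °C) into tert-butyl 2-[4-(benzyloxycarbonyloxy)phenyl]ethyl hexadecanedioate F5. TFA/CH2Cl2 would free the acid 16-{2-[4-(benzyloxycarbonyloxy)phenyl]ethoxy}-16-oxohexadecanoic acid F6. Mixed Kolbe coupling of F6 with 6 under the conditions of step 3 would give 2-[4-(benzyloxycarbonyloxy)phenyl]ethyl triacontanoate F7. Hydrogenolysis (H2, Pd/C, THF/EtOAc, rt) would cleave the benzyl carbonate to 10 under neutral conditions that cannot touch the alkyl ester.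

## Further compounds

F1 | step 3 | 1,3-dioxoisoindolin-2-yl 2-(4-acetoxyphenyl)ethyl hexadecanedioate | O=C(ON1C(=O)c2ccccc2C1=O)CCCCCCCCCCCCCCC(=O)OCCc1ccc(OC(C)=O)cc1
F2 | step 3 | pentadecylmagnesium bromide | CCCCCCCCCCCCCCC[Mg]Br
F3 | step 3 | dipentadecylzinc | CCCCCCCCCCCCCCC[Zn]CCCCCCCCCCCCCCC
F4 | step 1 | 4-(2-hydroxyethyl)phenyl acetate | CC(=O)Oc1ccc(CCO)cc1
F5 | step 4 | tert-butyl 2-[4-(benzyloxycarbonyloxy)phenyl]ethyl hexadecanedioate | CC(C)(C)OC(=O)CCCCCCCCCCCCCCC(=O)OCCc1ccc(OC(=O)OCc2ccccc2)cc1
F6 | step 4 | 16-{2-[4-(benzyloxycarbonyloxy)phenyl]ethoxy}-16-oxohexadecanoic acid | OC(=O)CCCCCCCCCCCCCCC(=O)OCCc1ccc(OC(=O)OCc2ccccc2)cc1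
F7 | step 4 | 2-[4-(benzyloxycarbonyloxy)phenyl]ethyl triacontanoate | CCCCCCCCCCCCCCCCCCCCCCCCCCCCCC(=O)OCCc1ccc(OC(=O)OCc2ccccc2)cc1
A1 | alternative 1 | triacontanoic acid | CCCCCCCCCCCCCCCCCCCCCCCCCCCCCC(=O)O
A2 | alternative 2 | dec-9-enoic acid | C=CCCCCCCCC(=O)O
A3 | alternative 2 | 2-(4-hydroxyphenyl)ethyl dec-9-enoate | C=CCCCCCCCC(=O)OCCc1ccc(O)cc1
A4 | alternative 2 | docos-1-ene | C=CCCCCCCCCCCCCCCCCCCCC
A5 | alternative 2 | 2-(4-hydroxyphenyl)ethyl triacont-9-enoate (E/Z mixture) | CCCCCCCCCCCCCCCCCCCCC=CCCCCCCCC(=O)OCCc1ccc(O)cc1
A6 | alternative 3 | 4-vinylphenyl acetate | C=Cc1ccc(OC(C)=O)cc1
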